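## Structural features

The target is a C15 germacrane-type lactone esterified with isovaleric acid. The carbons are numbered C1–C10 around the ten-membered carbocycle, C14 is the methyl on C10, C15 the methyl on C4, and C11–C13 are the lactone carbons on C7 (C12 carbonyl, C13 exocyclic methylene); these numbers are kept for every precursor. An ether oxygen joins C5 and C10 across the carbocycle and turns it into an 11-oxabicyclo[4.4.1]undecane built from two oxepanes, ring A (O, C5, C4, C3, C2, C1, C10) and ring B (O, C5, C6, C7, C8, C9, C10). Ring B carries the α-methylene-γ-butyrolactone trans-fused at C7–C8 and the isovalerate on C9; ring A carries only the C4 methyl. Four stereocentres are contiguous (C7, C8, C9, C10), with C10 a fully substituted ether carbon (O, C14, C1, C9) next to the acyloxy carbon C9; C5 and C4 follow across the bridge, and the configuration of C5 is not independent because the one-atom bridge forces both C–O bonds to the same face. Fragile groups are the exocyclic enoate (Michael acceptor, sensitive to radicals, hydride and base) and the hindered secondary ester; the bridging dialkyl ether is robust. The real difficulty is the medium ring locked by a transannular ether whose quaternary end C10 must be set relative to C9, C8 and C7. The key step exploits the 1,6-relationship of C5 and C10: if the oxygen is removed and C5 is bonded to C10, both oxepanes contract to cyclohexanes and the skeleton becomes a eudesmane-type decalin with C10 as an ordinary angular-methyl carbon, so the bridge can be made by inserting oxygen into that ring-fusion bond. In the decalin precursors β denotes the face of C14 and α the opposite face.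

## Logic of the disconnections

29 ⇒ 27 ⇒ 25 + 26, and 24 ⇒ 21 + 22. Bonds cut: the C11=C13 π bond (retro-elimination to a C13–N bond), the acyl–O9 bond and the C11–C13 σ bond. Reason: the enoate cannot survive the hydride, radical and enolate chemistry used earlier, and the isovalerate would compete in enolate formation. Gain: the end game reduces to the saturated lactone 21 with a silyl ether on O9. Demand: the lactone must be the only carbon acid when C13 is introduced, so the ester is put on after the aminomethylation and the methylene is unveiled last.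

21 ⇒ 20. Bond cut: C5–H. Reason: the bridgehead hydrogen is what remains of the ketal carbon left by an oxygen insertion. Gain: it links the ether to a rearrangement product. Demand: the bridgehead α-oxy cation must take hydride faster than it loses a proton toward C4.

20 ⇒ 18 (key). Bonds: the C10–O bond is cut and the C5–C10 bond is restored. In one sentence: a Criegee rearrangement of the decalin hydroperoxide 18 inserts the ether oxygen into the C5–C10 ring-fusion bond. Reason: both oxepanes, the ten-membered carbocycle and the quaternary ether carbon are traded for a decalin and an angular methyl group. Gain: no medium ring has to be closed, and C10 is a carbon stereocentre present from the first compound. Demand: C10 must migrate in preference to C4 and C6, and with retention.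

18 ⇒ 16. Bond cut: C5–OO (with C6–H). Reason: a tertiary hydroperoxide at a ring fusion comes from Markovnikov hydrogen-atom transfer and oxygen trapping at a trisubstituted alkene. Gain: the peroxide is replaced by the C5=C6 alkene. Demand: C5=C6 must be the only alkene, which is why the enoate is absent at this stage.

16 ⇒ 15 ⇒ 13 ⇒ 11. Bonds cut: O9–Si, the lactone C12–O8 bond, C9–H and C8–O. Reason: the trans-diequatorial 8α,9β-dioxygen pattern is the one obtained by α-oxidation and reduction of a C9 ketone when every reagent enters anti to C14. Gain: three functional groups collapse to one ketone flanked by a quaternary carbon, with a single enolisable position. Demand: oxaziridine and borohydride must both attack from the α face.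

11 ⇒ 10. Bond cut: C7–H. Reason: conjugate hydride addition to a C9 dienone sets C7 and leaves C5=C6 in place. Gain: C7 becomes sp2. Demand: 1,4- over 1,6-reduction and α-face delivery, the latter enforced by the catalyst.

10 ⇒ 9 ⇒ 6 + 7. Bonds cut: C7–C11, with oxygen moved back from C9 to C7. Reason: an ester enolate adds 1,2 to a cross-conjugated dienone and an oxidative 1,3-transposition then places the carbonyl at C9. Gain: ring B's substituents are traced to a plain dienone and ethyl acetate. Demand: the transposition must run toward C9 only; C5 cannot be oxidised.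

6 ⇒ 4 ⇒ 3 ⇒ 1 + 2. Bonds cut: the C8=C9 π bond and C4–C15 (as a methylene, then H2). Reason: the γ-carbon of the enone can be methylenated and the exocyclic alkene hydrogenated from the α face. Gain: the enantiopure bicyclic enone 1 is the only chiral starting material. Demand: α-face hydrogenation at C4 and no later γ-epimerisation.

## Other disconnections considered

Alternative 1: Cut the C10–O bond with the ten-membered carbocycle kept intact (the first idea for a bridged germacranolide). The forward key step is transannular alkoxymercuration–demercuration (Hg(OCOCF3)2, then NaBH4) of the 5-hydroxy-1(10)-ene A1, after the ten-membered ring has been closed by an intramolecular Nozaki–Hiyama–Kishi reaction (CrCl2/NiCl2) or ring-closing metathesis. The chosen plan is preferred for three reasons: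
- A1 needs a medium-ring closure on an open chain carrying four stereocentres, with the usual entropic and transannular cost.
- The configuration of C10 would be decided by which alkene face the C5 hydroxyl reaches, that is by the conformer population of a flexible ring. The allylic acyloxy group on C9 can also ionise under electrophilic activation. In the chosen plan C10 is a defined quaternary carbon that only exchanges one neighbour.
- Building the C7–C9 triad on an open chain costs more steps than functionalising a rigid decalin.

Alternative 2: Cut the C5–O and C10–C14 bonds (retron: cyclodecane-1,6-dione). The forward key step is ozonolysis of the tetrasubstituted C5=C10 alkene of the octalin A2 to the diketone A3, then methyl addition at C10 with transannular hemiketalisation onto C5 and silane reduction. It shares the ring-expansion logic, but the methyl nucleophile would have to distinguish two similar ketones and one face of a mobile ten-membered ring. In A3 both C9 and C4 are α to a ketone and can epimerise. The chosen plan avoids this because C14 is in place before the ring is opened and C10 migrates with retention.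

Alternative 3: Cut the C4–C5 bond and the C10–O bond. The forward key step is Baeyer–Villiger oxidation of the 2,2-disubstituted cyclohexanone A4 to the oxepanone A5 (C10 migrating with retention), then closure of ring A by intramolecular Barbier addition (SmI2) of C4 to the lactone carbonyl and reduction of the bridged hemiketal. The oxygen insertion is the same 1,2-shift, but the second oxepane would then need a C–C bond formed at a secondary radical or carbanion centre (C4) that cannot hold its configuration, in the presence of a second lactone carbonyl. Two ring-forming operations replace one, and the quaternary C10 of A4 would have to be made by enolate alkylation.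

Key step: step 11

Assumption: the SMILES is read as the C5–O–C10 bridged germacranolide described above, and the enantiopure octalone 1 is taken as a purchasable building block.

## Route

Step 1
Reactants: 1 (R)-4a-methyl-4,4a,5,6,7,8-hexahydronaphthalen-2(3H)-one; 2 dimethoxymethane
Product: 3 (R)-4a-methyl-8-methylidene-4,4a,5,6,7,8-hexahydronaphthalen-2(3H)-one
Conditions: CH2(OMe)2, POCl3, NaOAc, CHCl3, 60 °C
Reagents that add atoms: none
Why: Acid-promoted γ-methylenation of the enone through its extended dienol ether: the methoxymethyl cation attacks C4 and methanol is lost, the reaction type used for 6-methylenation of 3-oxo-4-ene steroids, whose enone is this octalone; no stereocentre is created.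

Step 2
Reactants: 3 (R)-4a-methyl-8-methylidene-4,4a,5,6,7,8-hexahydronaphthalen-2(3H)-one
Product: 4 (4aR,8S)-4a,8-dimethyl-4,4a,5,6,7,8-hexahydronaphthalen-2(3H)-one
Conditions: H2 (1 atm), RhCl(PPh3)3 (cat.), PhH/EtOH, rt
Reagents that add atoms: none
Why: Homogeneous hydrogenation should reduce only the 1,1-disubstituted exocyclic alkene and leave the trisubstituted enone alkene. Hydrogen should reach C4 from the α face, away from the syn-axial C14, so that C15 ends β (cis to C14), as in the hydrogenation of 6-methylene-3-oxo-4-ene steroids.

Step 3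
Reactants: 4 (4aR,8S)-4a,8-dimethyl-4,4a,5,6,7,8-hexahydronaphthalen-2(3H)-one
Product: 6 (4aR,8S)-4a,8-dimethyl-5,6,7,8-tetrahydronaphthalen-2(4aH)-one, via lithium dienolate 5 (not isolated)
Conditions: LiN(iPr)2, THF, −78 °C; then PhS(Cl)=NtBu, −78 °C
Reagents that add atoms: none
Why: Kinetic α′-deprotonation at C8 (no γ-deprotonation, so C4 is not touched) followed by sulfinimidoyl transfer and syn elimination (Mukaiyama dehydrogenation) should give the cross-conjugated dienone.

Step 4
Reactants: 6 (4aR,8S)-4a,8-dimethyl-5,6,7,8-tetrahydronaphthalen-2(4aH)-one; 7 ethyl acetate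
Product: 9 ethyl (4αH)-7ξ-hydroxy-13-noreudesma-5,8-dien-12-oate, via lithium enolate of ethyl acetate 8 (not isolated)
Conditions: 7, LiN(iPr)2, THF, −78 °C; then 6, −78 °C; aq. NH4Cl
Reagents that add atoms: none
Why: Kinetic 1,2-addition of a lithium ester enolate to the dienone carbonyl, both β-carbons being hindered (C9 neopentyl, C5 fully substituted). The configuration of the carbinol carbon C7 is irrelevant because it becomes sp2 in step 5.

Step 5
Reactants: 9 ethyl (4αH)-7ξ-hydroxy-13-noreudesma-5,8-dien-12-oate
Product: 10 ethyl (4αH)-9-oxo-13-noreudesma-5,7-dien-12-oate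
Conditions: [C5H5NH][CrO3Cl] (pyridinium chlorochromate), 4 Å MS, CH2Cl2, rt
Reagents that add atoms: none
Why: Babler–Dauben oxidative 1,3-transposition: the tertiary chromate ester shifts across C8=C9 and the secondary C9 chromate is oxidised. The alternative shift to C5 gives a tertiary chromate that cannot be oxidised and returns, so oxygen ends at C9 only.

Step 6
Reactants: 10 ethyl (4αH)-9-oxo-13-noreudesma-5,7-dien-12-oate
Product: 11 ethyl (4αH,7αH)-9-oxo-13-noreudesm-5-en-12-oate
Conditions: Cu(OAc)2·H2O (cat.), DTBM-SEGPHOS (cat., the enantiomer matched to α-face delivery), (EtO)2MeSiH, tBuOH, PhMe, 0 °C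
Reagents that add atoms: none
Why: A ligated monovalent copper hydride should add hydride 1,4 to C7 (1,6-addition is disfavoured because C5 is fully substituted) and tert-butanol protonates the copper enolate. The chiral bisphosphine is chosen to deliver hydride to the α face, placing the side chain β (cis to C14), the conjugate reduction established for 3-substituted cyclohexenones.

Step 7
Reactants: 11 ethyl (4αH,7αH)-9-oxo-13-noreudesm-5-en-12-oate
Product: 13 ethyl (4αH,7αH)-8α-hydroxy-9-oxo-13-noreudesm-5-en-12-oate, via potassium enolate 12 (not isolated)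
Conditions: KN(SiMe3)2, THF, −78 °C; then 2-(phenylsulfonyl)-3-phenyloxaziridine, −78 °C; aq. NH4Cl
Reagents that add atoms: 2-(phenylsulfonyl)-3-phenyloxaziridine, O=S(=O)(N1OC1c1ccccc1)c1ccccc1
Why: C8 is the only enolisable position of the C9 ketone because C10 is quaternary. The enolate should be oxidised by the N-sulfonyloxaziridine from the α face, anti to the β side chain on C7 and to the 1,3-related C14, giving the equatorial 8α-alcohol, which is also the thermodynamic epimer.

Step 8
Reactants: 13 ethyl (4αH,7αH)-8α-hydroxy-9-oxo-13-noreudesm-5-en-12-oate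
Product: 15 (4αH,7αH)-9β-hydroxy-13-noreudesm-5-en-12,8α-olide, via diol ester 14 (not isolated)
Conditions: NaBH4, MeOH, −20 °C; then PPTS (cat.), PhMe, 80 °C
Reagents that add atoms: none
Why: Borohydride should attack the C9 ketone axially from the α face (the β face is screened by the adjacent axial C14, as in angular-methyl decalones), giving the equatorial 9β-alcohol. Acid then closes the trans-fused γ-lactone from the diequatorial 8α-hydroxy ester; the 9β-hydroxyl cannot reach the ester.

Step 9
Reactants: 15 (4αH,7αH)-9β-hydroxy-13-noreudesm-5-en-12,8α-olide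
Product: 16 (4αH,7αH)-9β-(tert-butyldimethylsilyloxy)-13-noreudesm-5-en-12,8α-olide
Conditions: TBSOTf, 2,6-lutidine, CH2Cl2, −78 to 0 °C
Reagents that add atoms: tert-butyldimethylsilyl trifluoromethanesulfonate, CC(C)(C)[Si](C)(C)OS(=O)(=O)C(F)(F)F
Why: Silyl triflate with a hindered pyridine base silylates the hindered secondary alcohol. A silyl ether is the least electron-withdrawing cover for O9, which matters for the migration in step 11.

Step 10
Reactants: 16 (4αH,7αH)-9β-(tert-butyldimethylsilyloxy)-13-noreudesm-5-en-12,8α-olide
Product: 18 (4αH,7αH)-5ξ-hydroperoxy-9β-(tert-butyldimethylsilyloxy)-13-noreudesman-12,8α-olide, via triethylsilyl peroxide 17 (not isolated)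
Conditions: Co(thd)2 (cat., thd = 2,2,6,6-tetramethylheptane-3,5-dionate), Et3SiH, O2 (1 atm), ClCH2CH2Cl, rt; then PPTS, MeOH, 0 °C
Reagents that add atoms: dioxygen, O=O
Why: Mukaiyama–Isayama hydroperoxysilylation: a cobalt hydride transfers a hydrogen atom to C6 of the only alkene, the tertiary C5 radical traps O2 and the cobalt peroxide is silylated by the silane. Mild acid methanolysis then frees the hydroperoxide while the hindered silyl ether stays. Either C5 epimer serves because C5 becomes trigonal in step 11.

Step 11
Reactants: 18 (4αH,7αH)-5ξ-hydroperoxy-9β-(tert-butyldimethylsilyloxy)-13-noreudesman-12,8α-olide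
Product: 20 5-(4-nitrobenzoyloxy)-5,10-epoxy-9-(tert-butyldimethylsilyloxy)-13-norgermacran-12,8-olide (acyloxy group exo on C5; C4/C7/C8/C9/C10 as in the target), via 4-nitroperbenzoate 19 (not isolated)
Conditions: 4-O2NC6H4COCl, pyridine, DMAP (cat.), CH2Cl2, 0 °C to rt
Reagents that add atoms: 4-nitrobenzoyl chloride, O=C(Cl)c1ccc(cc1)[N+](=O)[O-]
Why: Acylation of the tertiary hydroperoxide gives perester 19, whose O–O bond heterolyses with a concerted 1,2-shift of C10 from C5 to the proximal oxygen (Criegee rearrangement), the C10–C5 bond lying antiperiplanar to the O–O bond; the bridgehead α-oxy cation and the 4-nitrobenzoate form a tight ion pair that should collapse to the acyloxy ketal 20. The closest known reaction is the rearrangement of 9-decalyl peresters to 1-acyloxy-1,6-epoxycyclodecanes, which is the same bicyclic skeleton. Both oxepanes (ring A and ring B) arise at once by ring expansion and not by end-to-end cyclisation: the ring-fusion bond is exchanged for the C10–O bond, so no medium-ring closure is involved. C10 migrates with retention, the new C–O bond forming where C5 was attached, so the quaternary ether centre inherits the angular-methyl configuration of the decalin. C5 becomes a ketal carbon whose configuration is fixed by the one-atom bridge, the carboxylate being able to occupy only the exo position. The selectivity needed is migration of C10 in preference to C4 and C6; all three can reach the antiperiplanar alignment by rotation about C5–O, so the choice follows migratory aptitude (tertiary over secondary over primary), helped by release of the 1,3-diaxial C14/C15 interaction and by keeping O9 as a silyl ether to limit inductive deactivation of C10. Lactone, silyl ether and the saturated framework are inert to these conditions.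

Step 12
Reactants: 20 5-(4-nitrobenzoyloxy)-5,10-epoxy-9-(tert-butyldimethylsilyloxy)-13-norgermacran-12,8-olide
Product: 21 (4S,5R,7R,8R,9S,10R)-5,10-epoxy-9-(tert-butyldimethylsilyloxy)-13-norgermacran-12,8-olide
Conditions: Et3SiH, TMSOTf (cat.), CH2Cl2, −78 to −40 °C; aq. NaHCO3
Reagents that add atoms: none
Why: The silyl triflate ionises the bridgehead acyloxy ketal to the α-oxy cation and triethylsilane delivers hydride (ionic hydrogenation of a ketal ester). Hydride can enter only from the exo side of the bicycle, so C5 takes the configuration dictated by C10.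

Step 13
Reactants: 21 (4S,5R,7R,8R,9S,10R)-5,10-epoxy-9-(tert-butyldimethylsilyloxy)-13-norgermacran-12,8-olide; 22 dimethylmethyleneiminium iodide
Product: 24 13-(dimethylamino)-5,10-epoxy-9-(tert-butyldimethylsilyloxy)germacran-12,8-olide (11ξ), via lithium lactone enolate 23 (not isolated)
Conditions: LiN(iPr)2, THF, −78 °C; then 22, −78 to 0 °C
Reagents that add atoms: none
Why: The γ-lactone is the only carbon acid, and its lithium enolate is aminomethylated by the iminium salt (Mannich reaction). The configuration at C11 is irrelevant because it becomes sp2 in step 16.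

Step 14
Reactants: 24 13-(dimethylamino)-5,10-epoxy-9-(tert-butyldimethylsilyloxy)germacran-12,8-olide (11ξ)
Product: 25 13-(dimethylamino)-5,10-epoxy-9-hydroxygermacran-12,8-olide (11ξ)
Conditions: HF·pyridine, THF/pyridine, 0 °C to rt; aq. NaHCO3
Reagents that add atoms: none
Why: Fluoride cleavage of the hindered silyl ether under buffered acidic conditions, which leave the lactone, the amine and the bridging ether untouched and generate no alkoxide.

Step 15
Reactants: 25 13-(dimethylamino)-5,10-epoxy-9-hydroxygermacran-12,8-olide (11ξ); 26 3-methylbutanoyl chloride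
Product: 27 13-(dimethylamino)-5,10-epoxy-9-(3-methylbutanoyloxy)germacran-12,8-olide (11ξ)
Conditions: 26, pyridine, DMAP (cat.), CH2Cl2, 0 °C to rt
Reagents that add atoms: none
Why: DMAP-catalysed acylation of the secondary alcohol. The amino group keeps the lactone α-position masked, so no conjugate addition to an enoate can interfere.

Step 16
Reactants: 27 13-(dimethylamino)-5,10-epoxy-9-(3-methylbutanoyloxy)germacran-12,8-olide (11ξ)
Product: 29 (4S,5R,7R,8R,9S,10R)-5,10-epoxy-9-(3-methylbutanoyloxy)germacr-11(13)-en-12,8-olide (CNP0274454.1), via ammonium iodide 28 (not isolated)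
Conditions: MeI, MeOH, rt; then NaHCO3 (aq.), EtOAc, rt
Reagents that add atoms: none
Why: N-Methylation to the quaternary ammonium salt and mild base-induced β-elimination (Hofmann-type, through the lactone enolate) unveil the exocyclic methylene in the last step. The isovalerate is inert to bicarbonate.

## Compound list

1 | (R)-4a-methyl-4,4a,5,6,7,8-hexahydronaphthalen-2(3H)-one | O=C1C=C2CCCC[C@]2(C)CC1 | starting material
2 | dimethoxymethane | COCOC | starting material
3 | (R)-4a-methyl-8-methylidene-4,4a,5,6,7,8-hexahydronaphthalen-2(3H)-one | O=C1C=C2C(=C)CCC[C@]2(C)CC1 | intermediate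
4 | (4aR,8S)-4a,8-dimethyl-4,4a,5,6,7,8-hexahydronaphthalen-2(3H)-one (C14 and C15 both β) | O=C1C=C2[C@@H](C)CCC[C@]2(C)CC1 | intermediate
5 | lithium dienolate of 4 (O on C7, C7=C8 and C5=C6) | [Li+].[O-]C1=CC[C@@]2(C)CCC[C@H](C)C2=C1 | intermediate
6 | (4aR,8S)-4a,8-dimethyl-5,6,7,8-tetrahydronaphthalen-2(4aH)-one | O=C1C=C[C@@]2(C)CCC[C@H](C)C2=C1 | intermediate
7 | ethyl acetate | CCOC(C)=O | starting material
8 | lithium enolate of ethyl acetate | [Li+].[O-]C(=C)OCC | intermediate
9 | ethyl (4αH)-7ξ-hydroxy-13-noreudesma-5,8-dien-12-oate | CCOC(=O)CC1(O)C=C[C@@]2(C)CCC[C@H](C)C2=C1 | intermediate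
10 | ethyl (4αH)-9-oxo-13-noreudesma-5,7-dien-12-oate | CCOC(=O)CC1=CC(=O)[C@@]2(C)CCC[C@H](C)C2=C1 | intermediate
11 | ethyl (4αH,7αH)-9-oxo-13-noreudesm-5-en-12-oate | CCOC(=O)C[C@@H]1CC(=O)[C@@]2(C)CCC[C@H](C)C2=C1 | intermediate
12 | potassium C8 enolate of 11 | CCOC(=O)C[C@@H]1C=C([O-])[C@@]2(C)CCC[C@H](C)C2=C1.[K+] | intermediate
13 | ethyl (4αH,7αH)-8α-hydroxy-9-oxo-13-noreudesm-5-en-12-oate | CCOC(=O)C[C@@H]1[C@@H](O)C(=O)[C@@]2(C)CCC[C@H](C)C2=C1 | intermediate
14 | ethyl (4αH,7αH)-8α,9β-dihydroxy-13-noreudesm-5-en-12-oate | CCOC(=O)C[C@@H]1[C@@H](O)[C@H](O)[C@@]2(C)CCC[C@H](C)C2=C1 | intermediate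
15 | (4αH,7αH)-9β-hydroxy-13-noreudesm-5-en-12,8α-olide | C[C@H]1CCC[C@]2(C)[C@@H](O)[C@@H]3OC(=O)C[C@H]3C=C12 | intermediate
16 | (4αH,7αH)-9β-(tert-butyldimethylsilyloxy)-13-noreudesm-5-en-12,8α-olide | C[C@H]1CCC[C@]2(C)[C@@H](O[Si](C)(C)C(C)(C)C)[C@@H]3OC(=O)C[C@H]3C=C12 | intermediate
17 | (4αH,7αH)-9β-(tert-butyldimethylsilyloxy)-5ξ-(triethylsilylperoxy)-13-noreudesman-12,8α-olide | C[C@H]1CCC[C@]2(C)[C@@H](O[Si](C)(C)C(C)(C)C)[C@@H]3OC(=O)C[C@H]3CC12OO[Si](CC)(CC)CC | intermediate
18 | (4αH,7αH)-5ξ-hydroperoxy-9β-(tert-butyldimethylsilyloxy)-13-noreudesman-12,8α-olide | C[C@H]1CCC[C@]2(C)[C@@H](O[Si](C)(C)C(C)(C)C)[C@@H]3OC(=O)C[C@H]3CC12OO | intermediate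
19 | (4αH,7αH)-5ξ-(4-nitrobenzoylperoxy)-9β-(tert-butyldimethylsilyloxy)-13-noreudesman-12,8α-olide | C[C@H]1CCC[C@]2(C)[C@@H](O[Si](C)(C)C(C)(C)C)[C@@H]3OC(=O)C[C@H]3CC12OOC(=O)c1ccc(cc1)[N+](=O)[O-] | intermediate
20 | 5-(4-nitrobenzoyloxy)-5,10-epoxy-9-(tert-butyldimethylsilyloxy)-13-norgermacran-12,8-olide (acyloxy exo on C5; other centres as in 21) | C1C(=O)O[C@@H]2[C@@H]1C[C@@]1(OC(=O)c3ccc(cc3)[N+](=O)[O-])O[C@](C)(CCC[C@@H]1C)[C@H]2O[Si](C)(C)C(C)(C)C | intermediate
21 | (4S,5R,7R,8R,9S,10R)-5,10-epoxy-9-(tert-butyldimethylsilyloxy)-13-norgermacran-12,8-olide | C1C(=O)O[C@@H]2[C@@H]1C[C@H]1O[C@](C)(CCC[C@@H]1C)[C@H]2O[Si](C)(C)C(C)(C)C | intermediate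
22 | dimethylmethyleneiminium iodide | C[N+](C)=C.[I-] | starting material
23 | lithium enolate of lactone 21 | C1=C([O-])O[C@@H]2[C@@H]1C[C@H]1O[C@](C)(CCC[C@@H]1C)[C@H]2O[Si](C)(C)C(C)(C)C.[Li+] | intermediate
24 | 13-(dimethylamino)-5,10-epoxy-9-(tert-butyldimethylsilyloxy)germacran-12,8-olide (11ξ; other centres as in 21) | CN(C)CC1C(=O)O[C@@H]2[C@@H]1C[C@H]1O[C@](C)(CCC[C@@H]1C)[C@H]2O[Si](C)(C)C(C)(C)C | intermediate
25 | 13-(dimethylamino)-5,10-epoxy-9-hydroxygermacran-12,8-olide (11ξ) | CN(C)CC1C(=O)O[C@@H]2[C@@H]1C[C@H]1O[C@](C)(CCC[C@@H]1C)[C@H]2O | intermediate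
26 | 3-methylbutanoyl chloride | CC(C)CC(Cl)=O | starting material
27 | 13-(dimethylamino)-5,10-epoxy-9-(3-methylbutanoyloxy)germacran-12,8-olide (11ξ) | CN(C)CC1C(=O)O[C@@H]2[C@@H]1C[C@H]1O[C@](C)(CCC[C@@H]1C)[C@H]2OC(=O)CC(C)C | intermediate
28 | 13-(trimethylammonio)-5,10-epoxy-9-(3-methylbutanoyloxy)germacran-12,8-olide iodide (11ξ) | C[N+](C)(C)CC1C(=O)O[C@@H]2[C@@H]1C[C@H]1O[C@](C)(CCC[C@@H]1C)[C@H]2OC(=O)CC(C)C.[I-] | intermediate
29 | (4S,5R,7R,8R,9S,10R)-5,10-epoxy-9-(3-methylbutanoyloxy)germacr-11(13)-en-12,8-olide (CNP0274454.1) | C=C1C(=O)O[C@@H]2[C@@H]1C[C@H]1O[C@](C)(CCC[C@@H]1C)[C@H]2OC(=O)CC(C)C | target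

## Step count and least certain steps

Total step count: 16. Longest linear sequence: 16 steps (1 to 29); compounds 2, 7, 22 and 26 are bought.

Step 11 (key step). What may go wrong: competing migration of the secondary C4 (expansion of ring A instead of cleavage of the ring fusion), or ionisation without a clean shift if the C9 oxygen lowers the aptitude of C10 too far; homolysis of the perester O–O bond is a further drain. Fallback (radical fragmentation, then transannular etherification): starting from 18, reduction with PPh3 should give the tertiary C5 alcohol F1. Alkoxy-radical β-fragmentation (PhI(OAc)2, I2, hν) cleaves C5–C10 toward the tertiary C10 radical and should give the cyclodecenone F2 (an exocyclic alkene isomer would serve equally). NaBH4 should give the C5 alcohol F3, and Hg(OCOCF3)2 followed by NaBH4 closes the C10–O bond in the Markovnikov sense. The fallback comes back to the route at 21.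

Step 12. What may go wrong: slow ionisation of the bridgehead ketal ester (the one-atom bridge twists the overlap between the oxygen lone pair and C5), and proton loss from the cation toward C4, which would erase the C4 centre, competing with capture by the weakly nucleophilic silane. Fallback (thiol capture, then radical reduction): starting from 20, PhSH with BF3·OEt2 at −78 °C should give the S-phenyl monothioketal F4, and Bu3SnH with AIBN in toluene at 80 °C replaces sulfur by hydrogen through the bridgehead α-oxy radical, which cannot lose a proton. The fallback comes back at 21.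

Step 6. What may go wrong: poor facial selectivity at C7, because the dienone ring is nearly flat and its faces differ only through the remote C14 and C1, or partial 1,6-reduction. Fallback (hydroxyl-directed hydrogenation instead of conjugate hydride): starting from 10, deprotonation at C11 with KN(SiMe3)2 and kinetic protonation with AcOH at −78 °C should give the deconjugated keto ester F4-free isomer, namely the 5,7(11)-dienoate F5. Enolate oxidation with the N-sulfonyloxaziridine should give the 8α-hydroxy ketone F6, and H2 with [Rh(nbd)(dppb)]BF4 delivers hydrogen to C7 from the face of the 8α-hydroxyl. The fallback comes back at 13.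

Step 10. What may go wrong: sluggish hydrogen-atom transfer to the hindered ring-fusion alkene, and over-reduction of the peroxide to the alcohol under the silane conditions. Fallback (ionic peroxymercuration instead of radical hydroperoxidation): starting from 16, Hg(OAc)2 with anhydrous H2O2 in ether should give the 6-(acetoxymercurio)-5-hydroperoxide F7, and NaBH4 in aqueous NaOH removes mercury. The fallback comes back at 18.

Step 2. What may go wrong: incomplete face selection in the hydrogenation, or later erosion of the C4 centre by epimerisation through dienol(ate)s in steps 3 to 5, since C4 is vinylogously acidic until step 6.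

## Further compounds

F1 | step 11 | (4αH,7αH)-5ξ-hydroxy-9β-(tert-butyldimethylsilyloxy)-13-noreudesman-12,8α-olide | C[C@H]1CCC[C@]2(C)[C@@H](O[Si](C)(C)C(C)(C)C)[C@@H]3OC(=O)C[C@H]3CC12O
F2 | step 11 | 5-oxo-9-(tert-butyldimethylsilyloxy)-13-norgermacr-1(10)-en-12,8-olide (alkene geometry open) | C[C@H]1CCC=C(C)[C@@H](O[Si](C)(C)C(C)(C)C)[C@@H]2OC(=O)C[C@H]2CC1=O
F3 | step 11 | (5R)-5-hydroxy-9-(tert-butyldimethylsilyloxy)-13-norgermacr-1(10)-en-12,8-olide | C[C@H]1CCC=C(C)[C@@H](O[Si](C)(C)C(C)(C)C)[C@@H]2OC(=O)C[C@H]2C[C@H]1O
F4 | step 12 | 5-(phenylsulfanyl)-5,10-epoxy-9-(tert-butyldimethylsilyloxy)-13-norgermacran-12,8-olide | C1C(=O)O[C@@H]2[C@@H]1C[C@@]1(Sc3ccccc3)O[C@](C)(CCC[C@@H]1C)[C@H]2O[Si](C)(C)C(C)(C)C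
F5 | step 6 | ethyl (4αH)-9-oxo-13-noreudesma-5,7(11)-dien-12-oate | CCOC(=O)C=C1CC(=O)[C@@]2(C)CCC[C@H](C)C2=C1
F6 | step 6 | ethyl (4αH)-8α-hydroxy-9-oxo-13-noreudesma-5,7(11)-dien-12-oate | CCOC(=O)C=C1[C@@H](O)C(=O)[C@@]2(C)CCC[C@H](C)C2=C1
F7 | step 10 | (4αH,7αH)-6ξ-(acetoxymercurio)-5ξ-hydroperoxy-9β-(tert-butyldimethylsilyloxy)-13-noreudesman-12,8α-olide | C[C@H]1CCC[C@]2(C)[C@@H](O[Si](C)(C)C(C)(C)C)[C@@H]3OC(=O)C[C@H]3C([Hg]OC(C)=O)C12OO
A1 | alternative 1 | (1(10)E)-5-hydroxy-9-(3-methylbutanoyloxy)germacra-1(10),11(13)-dien-12,8-olide | C=C1C(=O)O[C@@H]2[C@@H]1C[C@@H](O)[C@@H](C)CC/C=C(C)/[C@H]2OC(=O)CC(C)C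
A2 | alternative 2 | (4αH,7αH)-9β-(tert-butyldimethylsilyloxy)-13,14-dinoreudesm-5(10)-en-12,8α-olide | C[C@H]1CCCC2=C1C[C@@H]1CC(=O)O[C@H]1[C@@H]2O[Si](C)(C)C(C)(C)C
A3 | alternative 2 | 5,10-dioxo-9-(tert-butyldimethylsilyloxy)-13,14-dinorgermacran-12,8-olide | C[C@H]1CCCC(=O)[C@@H](O[Si](C)(C)C(C)(C)C)[C@@H]2OC(=O)C[C@H]2CC1=O
A4 | alternative 3 | 7-(tert-butyldimethylsilyloxy)-6-(4-iodopentyl)-6-methyl-hexahydrobenzofuran-2,5-dione (cyclohexanone with C5 ketone; C7/C8/C9/C10 as in 16) | CC(I)CCC[C@@]1(C)C(=O)C[C@@H]2CC(=O)O[C@H]2[C@@H]1O[Si](C)(C)C(C)(C)C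
A5 | alternative 3 | Baeyer–Villiger oxepanone of A4 (oxygen between C5 and C10) | CC(I)CCC[C@@]1(C)OC(=O)C[C@@H]2CC(=O)O[C@H]2[C@@H]1O[Si](C)(C)C(C)(C)C
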